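The route rests on closing the five-membered ring at C1–C2 (daucane numbering) by a hydrogen-atom-transfer radical cyclization of an alkene onto an aldehyde. In one operation the exocyclic CH2 of a 1,1-disubstituted alkene becomes the C15 methyl, C1 becomes quaternary and C2 a carbinol, with both stereocentres set. The step exploits the 1,3-diol C4–O/C6–O that flanks C5: tied as an acetonide, it gives a cis-fused dioxane template that directs allyl and hydroxyl to the convex face. The precursor is a monocyclic dioxane aldehyde bearing a penta-1,4-dien-2-yl group; ring-closing metathesis later builds the trans-fused seven-membered ring (C8=C9).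

Key step: step 10

Remark on the chemistry: atom labels follow daucane numbering (C1 quaternary ring-fusion carbon with methyl C15, C2 carbinol CH, C3 CH2, C4 carbinol carbon with isopropyl, C5 ring-fusion CH, C6 acyloxy CH, C7 CH2, C8=C9 with methyl C14 on C8, C10 CH2), the target is (1R,2S,4R,5S,6S), and compounds 1, 5, 12, 23 and 27 are assumed to be purchased.

Step 1
Reactants: 1 tert-butyl(but-3-yn-1-yloxy)dimethylsilane; 2 ethyl chloroformate
Product: 4 ethyl 5-[(tert-butyldimethylsilyl)oxy]pent-2-ynoate, via lithium acetylide 3 (not isolated)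
Conditions: n-BuLi, THF, −78 °C; then 2, −78 °C to rt
Reagents that add atoms: none
Why: Deprotonation of the terminal alkyne and C-acylation of the lithium acetylide with the chloroformate is a standard alkynoate synthesis, and no stereocentre is formed.

Step 2
Reactants: 4 ethyl 5-[(tert-butyldimethylsilyl)oxy]pent-2-ynoate; 5 isopropylmagnesium chloride
Product: 8 ethyl (2E)-5-[(tert-butyldimethylsilyl)oxy]-3-(propan-2-yl)pent-2-enoate, via isopropylcopper 6 (not isolated), via alkenylcopper adduct 7 (not isolated)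
Conditions: CuI, THF, −40 °C; then 4, −78 °C; MeOH, −78 °C
Reagents that add atoms: none
Why: Syn-carbocupration of the alkynoate places isopropyl and copper cis, and protonation of the alkenylcopper at −78 °C with retention should give the (E)-enoate in which the ester and the CH2CH2OTBS chain are cis.

Step 3
Reactants: 8 ethyl (2E)-5-[(tert-butyldimethylsilyl)oxy]-3-(propan-2-yl)pent-2-enoate
Product: 9 (2E)-5-[(tert-butyldimethylsilyl)oxy]-3-(propan-2-yl)pent-2-en-1-ol
Conditions: iBu2AlH (DIBAL-H), CH2Cl2, −78 °C; aq potassium sodium tartrate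
Reagents that add atoms: none
Why: 1,2-Reduction of the unsaturated ester with DIBAL-H should give the allylic alcohol without change of the alkene geometry.

Step 4
Reactants: 9 (2E)-5-[(tert-butyldimethylsilyl)oxy]-3-(propan-2-yl)pent-2-en-1-ol
Product: 10 [(2R,3R)-3-{2-[(tert-butyldimethylsilyl)oxy]ethyl}-3-(propan-2-yl)oxiran-2-yl]methanol
Conditions: Ti(OiPr)4 (10 mol %), D-(−)-diethyl tartrate (12 mol %), t-BuOOH, 4 Å MS, CH2Cl2, −20 °C
Reagents that add atoms: tert-butyl hydroperoxide, CC(C)(C)OO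
Why: Sharpless asymmetric epoxidation of the trisubstituted allylic alcohol with the D-(−)-tartrate catalyst should deliver oxygen to the face that gives the (2R,3R)-epoxy alcohol, which fixes the tertiary C4–O centre and keeps CH2OH cis to the C3 chain.

Step 5
Reactants: 11 2,3-dibromoprop-1-ene; 12 vinylmagnesium bromide
Product: 13 2-bromopenta-1,4-diene
Conditions: CuI (5 mol %), THF, 0 °C
Reagents that add atoms: none
Why: Copper-catalysed allylic substitution of the allylic bromide by the vinyl Grignard reagent leaves the vinylic bromide untouched, and the SN2 and SN2' pathways give the same diene.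

Step 6
Reactants: 10 [(2R,3R)-3-{2-[(tert-butyldimethylsilyl)oxy]ethyl}-3-(propan-2-yl)oxiran-2-yl]methanol; 13 2-bromopenta-1,4-diene
Product: 15 (2S,3R)-5-[(tert-butyldimethylsilyl)oxy]-2-(penta-1,4-dien-2-yl)-3-(propan-2-yl)pentane-1,3-diol, via dienyl Grignard reagent 14 (not isolated)
Conditions: Mg, THF, 40 °C; then CuI (10 mol %), 10, −30 to 0 °C; aq NH4Cl
Reagents that add atoms: none
Why: Copper-catalysed SN2 opening of the 2,3-epoxy alcohol by the alkenyl Grignard reagent should occur at C5, the only non-quaternary epoxide carbon, with inversion, which sets C5 relative to C4 and turns the epoxide oxygen into the tertiary C4 hydroxyl of a 1,3-diol.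

Step 7
Reactants: 15 (2S,3R)-5-[(tert-butyldimethylsilyl)oxy]-2-(penta-1,4-dien-2-yl)-3-(propan-2-yl)pentane-1,3-diol
Product: 16 tert-butyldimethyl{2-[(4R,5S)-2,2-dimethyl-5-(penta-1,4-dien-2-yl)-4-(propan-2-yl)-1,3-dioxan-4-yl]ethoxy}silane
Conditions: 2,2-dimethoxypropane, PPTS (cat.), CH2Cl2, rt
Reagents that add atoms: 2,2-dimethoxypropane, COC(C)(C)OC
Why: Acid-catalysed transacetalisation ties the C4 and C6 hydroxyls into a 1,3-dioxane (acetonide), which protects both and later serves as the cis-fused template.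

Step 8
Reactants: 16 tert-butyldimethyl{2-[(4R,5S)-2,2-dimethyl-5-(penta-1,4-dien-2-yl)-4-(propan-2-yl)-1,3-dioxan-4-yl]ethoxy}silane
Product: 17 2-[(4R,5S)-2,2-dimethyl-5-(penta-1,4-dien-2-yl)-4-(propan-2-yl)-1,3-dioxan-4-yl]ethan-1-ol
Conditions: Bu4NF (TBAF), THF, 0 °C to rt
Reagents that add atoms: none
Why: Fluoride cleavage of the primary silyl ether should leave the acetonide and the skipped diene untouched.

Step 9
Reactants: 17 2-[(4R,5S)-2,2-dimethyl-5-(penta-1,4-dien-2-yl)-4-(propan-2-yl)-1,3-dioxan-4-yl]ethan-1-ol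
Product: 18 2-[(4R,5S)-2,2-dimethyl-5-(penta-1,4-dien-2-yl)-4-(propan-2-yl)-1,3-dioxan-4-yl]acetaldehyde
Conditions: TEMPO (cat.), PhI(OAc)2, CH2Cl2, rt
Reagents that add atoms: none
Why: TEMPO/PhI(OAc)2 oxidation of the primary alcohol stops at the aldehyde under non-basic conditions, which avoids β-elimination of the C4 oxygen.

Step 10
Reactants: 18 2-[(4R,5S)-2,2-dimethyl-5-(penta-1,4-dien-2-yl)-4-(propan-2-yl)-1,3-dioxan-4-yl]acetaldehyde
Product: 19 (4aS,5R,6S,7aR)-2,2,5-trimethyl-7a-(propan-2-yl)-5-(prop-2-en-1-yl)hexahydro-4H-cyclopenta[d][1,3]dioxin-6-ol (cis-fused; position 5 is C1 and position 6 is C2 of the daucane)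
Conditions: Fe(acac)3 (30 mol %), PhSiH3 (2.5 equiv), EtOH, 60 °C
Reagents that add atoms: none
Why: An iron hydride formed from Fe(acac)3 and PhSiH3 transfers a hydrogen atom to the CH2 terminus (C15) of the 1,1-disubstituted alkene, the tertiary C1 radical adds to the aldehyde carbon C2, and the resulting alkoxy radical is reduced by divalent iron and protonated by ethanol. The closest known reaction types are the HAT-initiated radical cyclization of alkene-tethered ketones and the iron-catalysed radical addition of unactivated alkenes to aldehydes. The cyclopentane (C1–C2–C3–C4–C5) closes in the 5-exo-trig mode onto the C=O group and is cis-fused to the dioxane. C1 and C2 are controlled by a chair-like transition state on this template in which isopropyl (C4), C6 (C5), allyl (C1) and the carbonyl oxygen (C2) are pseudo-equatorial, so allyl and hydroxyl should end on the convex face and the new methyl syn to the dioxane and trans to the hydroxyl. The step needs hydrogen-atom transfer to the 1,1-disubstituted alkene and not to the allyl group, which the faster reaction of the more substituted alkene (tertiary radical) secures, and capture of the alkoxy radical before β-scission, which the reducing protic iron medium provides.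

Step 11
Reactants: 19 (4aS,5R,6S,7aR)-2,2,5-trimethyl-7a-(propan-2-yl)-5-(prop-2-en-1-yl)hexahydro-4H-cyclopenta[d][1,3]dioxin-6-ol
Product: 20 tert-butyldimethylsilyl ether of 19 at the C2 oxygen, (4aS,5R,6S,7aR)-6-[(tert-butyldimethylsilyl)oxy]-2,2,5-trimethyl-7a-(propan-2-yl)-5-(prop-2-en-1-yl)hexahydro-4H-cyclopenta[d][1,3]dioxine
Conditions: TBSOTf, 2,6-lutidine, CH2Cl2, −78 to 0 °C
Reagents that add atoms: tert-butyldimethylsilyl trifluoromethanesulfonate, CC(C)(C)[Si](C)(C)OS(=O)(=O)C(F)(F)F
Why: Silylation of the only free hydroxyl (secondary C2–OH) with the silyl triflate masks it for the later acylation at C6, and the acetonide tolerates the buffered conditions.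

Step 12
Reactants: 20 (4aS,5R,6S,7aR)-6-[(tert-butyldimethylsilyl)oxy]-2,2,5-trimethyl-7a-(propan-2-yl)-5-(prop-2-en-1-yl)hexahydro-4H-cyclopenta[d][1,3]dioxine
Product: 21 (1R,2S,3R,4S)-4-[(tert-butyldimethylsilyl)oxy]-2-(hydroxymethyl)-3-methyl-1-(propan-2-yl)-3-(prop-2-en-1-yl)cyclopentan-1-ol
Conditions: PPTS, MeOH, rt
Reagents that add atoms: none
Why: Mild acid-catalysed methanolysis should remove the strained acetonide of the hindered 1,3-diol while the secondary silyl ether survives.

Step 13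
Reactants: 21 (1R,2S,3R,4S)-4-[(tert-butyldimethylsilyl)oxy]-2-(hydroxymethyl)-3-methyl-1-(propan-2-yl)-3-(prop-2-en-1-yl)cyclopentan-1-ol
Product: 22 (1R,2R,3S,5R)-3-[(tert-butyldimethylsilyl)oxy]-5-hydroxy-2-methyl-5-(propan-2-yl)-2-(prop-2-en-1-yl)cyclopentane-1-carbaldehyde
Conditions: TEMPO (cat.), PhI(OAc)2, CH2Cl2, rt
Reagents that add atoms: none
Why: TEMPO/PhI(OAc)2 oxidises the primary alcohol to the aldehyde (the tertiary alcohol cannot be oxidised), and C5 already has its more stable configuration, trans to both allyl and isopropyl.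

Step 14
Reactants: 22 (1R,2R,3S,5R)-3-[(tert-butyldimethylsilyl)oxy]-5-hydroxy-2-methyl-5-(propan-2-yl)-2-(prop-2-en-1-yl)cyclopentane-1-carbaldehyde; 23 3-bromo-2-methylprop-1-ene
Product: 25 (1R,2S,3R,4S)-4-[(tert-butyldimethylsilyl)oxy]-2-[(1S)-1-hydroxy-3-methylbut-3-en-1-yl]-3-methyl-1-(propan-2-yl)-3-(prop-2-en-1-yl)cyclopentan-1-ol, via 2-methylallylindium sesquibromide 24 (not isolated)
Conditions: In powder, THF/H2O (1:1), rt
Reagents that add atoms: none
Why: The indium-mediated Barbier allylation in aqueous THF should proceed through a chelate between the aldehyde oxygen and the cis C4 hydroxyl, and attack on the exposed face away from the ring gives the (6S) alcohol (anti-1,3-diol).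

Step 15
Reactants: 25 (1R,2S,3R,4S)-4-[(tert-butyldimethylsilyl)oxy]-2-[(1S)-1-hydroxy-3-methylbut-3-en-1-yl]-3-methyl-1-(propan-2-yl)-3-(prop-2-en-1-yl)cyclopentan-1-ol
Product: 26 (1R,2S,4R,5S,6S)-2-[(tert-butyldimethylsilyl)oxy]dauc-8-ene-4,6-diol (trans-fused hydroazulene)
Conditions: second-generation Grubbs catalyst [(H2IMes)(PCy3)Cl2Ru=CHPh] (5 mol %), CH2Cl2 (2 mM), 40 °C
Reagents that add atoms: none
Why: Ring-closing metathesis of the allyl and 2-methylallyl groups, which sit trans on C1 and C5, should close the trans-fused cycloheptene and form the trisubstituted C8=C9 alkene with loss of ethene.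

Step 16
Reactants: 26 (1R,2S,4R,5S,6S)-2-[(tert-butyldimethylsilyl)oxy]dauc-8-ene-4,6-diol; 27 4-[(tert-butyldimethylsilyl)oxy]benzoic acid
Product: 29 (1R,2S,4R,5S,6S)-2-[(tert-butyldimethylsilyl)oxy]-4-hydroxydauc-8-en-6-yl 4-[(tert-butyldimethylsilyl)oxy]benzoate, via mixed anhydride 28 (not isolated)
Conditions: 2,4,6-trichlorobenzoyl chloride, Et3N, THF, rt; then 26, DMAP, toluene, 60 °C
Reagents that add atoms: none
Why: Yamaguchi esterification acylates the secondary C6 hydroxyl through the mixed anhydride, while the tertiary C4 hydroxyl is too hindered to react and C2 is silylated.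

Step 17
Reactants: 29 (1R,2S,4R,5S,6S)-2-[(tert-butyldimethylsilyl)oxy]-4-hydroxydauc-8-en-6-yl 4-[(tert-butyldimethylsilyl)oxy]benzoate
Product: 30 (1R,2S,4R,5S,6S)-2,4-dihydroxydauc-8-en-6-yl 4-hydroxybenzoate
Conditions: HF·pyridine, pyridine/THF, 0 °C to rt
Reagents that add atoms: none
Why: Fluoride-mediated desilylation with buffered HF·pyridine should remove the aryl and the secondary alkyl silyl ether without touching the benzoate, the tertiary alcohol or the alkene.

Compound list
1 | tert-butyl(but-3-yn-1-yloxy)dimethylsilane | C#CCCO[Si](C)(C)C(C)(C)C | starting material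
2 | ethyl chloroformate | CCOC(=O)Cl | starting material
3 | {4-[(tert-butyldimethylsilyl)oxy]but-1-yn-1-yl}lithium (lithium acetylide) | [Li]C#CCCO[Si](C)(C)C(C)(C)C | intermediate
4 | ethyl 5-[(tert-butyldimethylsilyl)oxy]pent-2-ynoate | CCOC(=O)C#CCCO[Si](C)(C)C(C)(C)C | intermediate
5 | isopropylmagnesium chloride | CC(C)[Mg]Cl | starting material
6 | isopropylcopper | CC(C)[Cu] | intermediate
7 | ethyl (2Z)-5-[(tert-butyldimethylsilyl)oxy]-2-cuprio-3-(propan-2-yl)pent-2-enoate (copper cis to isopropyl) | CCOC(=O)/C([Cu])=C(\CCO[Si](C)(C)C(C)(C)C)C(C)C | intermediate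
8 | ethyl (2E)-5-[(tert-butyldimethylsilyl)oxy]-3-(propan-2-yl)pent-2-enoate | CCOC(=O)/C=C(\CCO[Si](C)(C)C(C)(C)C)C(C)C | intermediate
9 | (2E)-5-[(tert-butyldimethylsilyl)oxy]-3-(propan-2-yl)pent-2-en-1-ol | OC/C=C(\CCO[Si](C)(C)C(C)(C)C)C(C)C | intermediate
10 | [(2R,3R)-3-{2-[(tert-butyldimethylsilyl)oxy]ethyl}-3-(propan-2-yl)oxiran-2-yl]methanol | OC[C@H]1O[C@]1(CCO[Si](C)(C)C(C)(C)C)C(C)C | intermediate
11 | 2,3-dibromoprop-1-ene | C=C(Br)CBr | starting material
12 | vinylmagnesium bromide | C=C[Mg]Br | starting material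
13 | 2-bromopenta-1,4-diene | C=C(Br)CC=C | intermediate
14 | penta-1,4-dien-2-ylmagnesium bromide | C=C(CC=C)[Mg]Br | intermediate
15 | (2S,3R)-5-[(tert-butyldimethylsilyl)oxy]-2-(penta-1,4-dien-2-yl)-3-(propan-2-yl)pentane-1,3-diol | OC[C@H](C(=C)CC=C)[C@@](O)(CCO[Si](C)(C)C(C)(C)C)C(C)C | intermediate
16 | tert-butyldimethyl{2-[(4R,5S)-2,2-dimethyl-5-(penta-1,4-dien-2-yl)-4-(propan-2-yl)-1,3-dioxan-4-yl]ethoxy}silane | CC1(C)OC[C@H](C(=C)CC=C)[C@@](CCO[Si](C)(C)C(C)(C)C)(C(C)C)O1 | intermediate
17 | 2-[(4R,5S)-2,2-dimethyl-5-(penta-1,4-dien-2-yl)-4-(propan-2-yl)-1,3-dioxan-4-yl]ethan-1-ol | CC1(C)OC[C@H](C(=C)CC=C)[C@@](CCO)(C(C)C)O1 | intermediate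
18 | 2-[(4R,5S)-2,2-dimethyl-5-(penta-1,4-dien-2-yl)-4-(propan-2-yl)-1,3-dioxan-4-yl]acetaldehyde | CC1(C)OC[C@H](C(=C)CC=C)[C@@](CC=O)(C(C)C)O1 | intermediate
19 | (4aS,5R,6S,7aR)-2,2,5-trimethyl-7a-(propan-2-yl)-5-(prop-2-en-1-yl)hexahydro-4H-cyclopenta[d][1,3]dioxin-6-ol | CC1(C)OC[C@@H]2[C@@](C)(CC=C)[C@@H](O)C[C@]2(C(C)C)O1 | intermediate
20 | (4aS,5R,6S,7aR)-6-[(tert-butyldimethylsilyl)oxy]-2,2,5-trimethyl-7a-(propan-2-yl)-5-(prop-2-en-1-yl)hexahydro-4H-cyclopenta[d][1,3]dioxine | CC1(C)OC[C@@H]2[C@@](C)(CC=C)[C@@H](O[Si](C)(C)C(C)(C)C)C[C@]2(C(C)C)O1 | intermediate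
21 | (1R,2S,3R,4S)-4-[(tert-butyldimethylsilyl)oxy]-2-(hydroxymethyl)-3-methyl-1-(propan-2-yl)-3-(prop-2-en-1-yl)cyclopentan-1-ol | OC[C@@H]1[C@@](C)(CC=C)[C@@H](O[Si](C)(C)C(C)(C)C)C[C@@]1(O)C(C)C | intermediate
22 | (1R,2R,3S,5R)-3-[(tert-butyldimethylsilyl)oxy]-5-hydroxy-2-methyl-5-(propan-2-yl)-2-(prop-2-en-1-yl)cyclopentane-1-carbaldehyde | O=C[C@@H]1[C@@](C)(CC=C)[C@@H](O[Si](C)(C)C(C)(C)C)C[C@@]1(O)C(C)C | intermediate
23 | 3-bromo-2-methylprop-1-ene | CC(=C)CBr | starting material
24 | 2-methylallylindium sesquibromide | CC(=C)C[In](Br)CC(C)=C.CC(=C)C[In](Br)Br | intermediate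
25 | (1R,2S,3R,4S)-4-[(tert-butyldimethylsilyl)oxy]-2-[(1S)-1-hydroxy-3-methylbut-3-en-1-yl]-3-methyl-1-(propan-2-yl)-3-(prop-2-en-1-yl)cyclopentan-1-ol | CC(=C)C[C@H](O)[C@@H]1[C@@](C)(CC=C)[C@@H](O[Si](C)(C)C(C)(C)C)C[C@@]1(O)C(C)C | intermediate
26 | (1R,2S,4R,5S,6S)-2-[(tert-butyldimethylsilyl)oxy]dauc-8-ene-4,6-diol | CC1=CC[C@]2(C)[C@@H]([C@@H](O)C1)[C@](O)(C(C)C)C[C@@H]2O[Si](C)(C)C(C)(C)C | intermediate
27 | 4-[(tert-butyldimethylsilyl)oxy]benzoic acid | CC(C)(C)[Si](C)(C)Oc1ccc(cc1)C(O)=O | starting material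
28 | 4-[(tert-butyldimethylsilyl)oxy]benzoic 2,4,6-trichlorobenzoic anhydride | CC(C)(C)[Si](C)(C)Oc1ccc(cc1)C(=O)OC(=O)c1c(Cl)cc(Cl)cc1Cl | intermediate
29 | (1R,2S,4R,5S,6S)-2-[(tert-butyldimethylsilyl)oxy]-4-hydroxydauc-8-en-6-yl 4-[(tert-butyldimethylsilyl)oxy]benzoate | CC1=CC[C@]2(C)[C@@H]([C@@H](OC(=O)c3ccc(O[Si](C)(C)C(C)(C)C)cc3)C1)[C@](O)(C(C)C)C[C@@H]2O[Si](C)(C)C(C)(C)C | intermediate
30 | (1R,2S,4R,5S,6S)-2,4-dihydroxydauc-8-en-6-yl 4-hydroxybenzoate | CC1=CC[C@]2(C)[C@@H]([C@@H](OC(=O)c3ccc(O)cc3)C1)[C@](O)(C(C)C)C[C@@H]2O | target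

Total step count: 17. Longest linear sequence: 16 steps (steps 1–4 and 6–17, from 1 to 30); step 5 is a one-step side branch.

Steps most likely to fail

Step 10. The ring closure may be reversible, because the cyclopentyloxy radical can fragment back to the tertiary radical faster than it is reduced. The tertiary radical may also be reduced to the alkane, or hydrogen-atom transfer may move the skipped diene into conjugation. The fallback sets out from aldehyde 18 and comes back at 19. It changes the bond-forming event from a radical addition to a polar one: hydrogen-atom transfer from a hydride of the salen complex of cobalt, Co(salen), with PhSiH3 in the presence of CrCl2. The C1 radical is then captured by divalent chromium, and the tertiary alkylchromium species adds irreversibly to the aldehyde in the manner of a Nozaki–Hiyama–Kishi reaction on the same dioxane template. This fallback makes no new compound (F0).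

Step 6. SN2 attack of a branched alkenyl nucleophile at the neopentyl-like C5 may be slow, so that opening by bromide (halohydrin formation) or Payne rearrangement of the epoxy alkoxide competes. The fallback sets out from epoxy alcohol 10 and comes back at diol 15. It brings in C1 as a slim sp nucleophile and adds the allyl group afterwards:
- Silylation with Me3SiCl/Et3N should give [(2R,3R)-3-{2-[(tert-butyldimethylsilyl)oxy]ethyl}-3-(propan-2-yl)oxiran-2-yl]methyl trimethylsilyl ether F1.
- BF3·OEt2-mediated opening at C5 with lithium (trimethylsilyl)acetylide (inversion) should give (3R,4S)-1-[(tert-butyldimethylsilyl)oxy]-3-(propan-2-yl)-6-(trimethylsilyl)-4-[(trimethylsilyloxy)methyl]hex-5-yn-3-ol F2.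
- K2CO3 in MeOH removes both trimethylsilyl groups to give (2S,3R)-5-[(tert-butyldimethylsilyl)oxy]-2-ethynyl-3-(propan-2-yl)pentane-1,3-diol F3.
- Hydroxyl-assisted Markovnikov allylindation of the terminal alkyne (allyl bromide, In, THF) places the allyl group on the internal carbon and gives 15.

Step 14. Facial selectivity may be poor if the chelate is incomplete, and the β-hydroxy aldehyde may fragment by retro-aldol cleavage or lose water. The fallback sets out from the C6-epimer mixture of 25 and comes back at 25. It sets C6 by reagent-controlled reduction instead of C–C bond formation. Dess–Martin oxidation of the secondary hydroxyl should give 1-[(1R,2R,3S,5R)-3-[(tert-butyldimethylsilyl)oxy]-5-hydroxy-2-methyl-5-(propan-2-yl)-2-(prop-2-en-1-yl)cyclopentyl]-3-methylbut-3-en-1-one F4, handled cold and without base to keep the alkene out of conjugation. Corey–Bakshi–Shibata reduction with the (R)-oxazaborolidine and BH3·SMe2 then differentiates the bulky ring side from the CH2 side and should give the (6S) alcohol 25.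

Further compounds
F0 | step 10 | none | none
F1 | step 6 | [(2R,3R)-3-{2-[(tert-butyldimethylsilyl)oxy]ethyl}-3-(propan-2-yl)oxiran-2-yl]methyl trimethylsilyl ether | C[Si](C)(C)OC[C@H]1O[C@]1(CCO[Si](C)(C)C(C)(C)C)C(C)C
F2 | step 6 | (3R,4S)-1-[(tert-butyldimethylsilyl)oxy]-3-(propan-2-yl)-6-(trimethylsilyl)-4-[(trimethylsilyloxy)methyl]hex-5-yn-3-ol | C[Si](C)(C)OC[C@H](C#C[Si](C)(C)C)[C@@](O)(CCO[Si](C)(C)C(C)(C)C)C(C)C
F3 | step 6 | (2S,3R)-5-[(tert-butyldimethylsilyl)oxy]-2-ethynyl-3-(propan-2-yl)pentane-1,3-diol | OC[C@H](C#C)[C@@](O)(CCO[Si](C)(C)C(C)(C)C)C(C)C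
F4 | step 14 | 1-[(1R,2R,3S,5R)-3-[(tert-butyldimethylsilyl)oxy]-5-hydroxy-2-methyl-5-(propan-2-yl)-2-(prop-2-en-1-yl)cyclopentyl]-3-methylbut-3-en-1-one | CC(=C)CC(=O)[C@@H]1[C@@](C)(CC=C)[C@@H](O[Si](C)(C)C(C)(C)C)C[C@@]1(O)C(C)C
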